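**Retrosynthetic overview**
- Target 4-quinolone ⇒ open the N1–C2 bond and put back four hydrogens (C2–C3 and the ring closure): a saturated ortho-(methylamino)phenyl heptadecyl ketone. In the forward direction, one Cu/TEMPO operation desaturates the ketone, closes the ring by N–C bond formation, and desaturates again.
- Amino ketone ⇒ aryl–C(=O) disconnection: N-methylaniline + octadecanenitrile (ortho-acylation). The nitrile carbon becomes C4, its α- and β-carbons become C3 and C2, and the remaining 15 carbons are the pentadecyl chain.
- Ring order: the benzene ring is bought (it already carries N–CH3); the nitrogen ring is formed last. Compound numbers follow the forward order of the steps.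

Assumption: the target has no stereocentre (it is achiral), so "single enantiomer" calls for no stereocontrol; the one transient stereocentre (C2 of intermediate 7) is racemic and is erased in the same flask.

**Step 1**
Reactants: 1 N-methylaniline; 2 octadecanenitrile (stearonitrile)
Product: 5 1-[2-(methylamino)phenyl]octadecan-1-one, via aminodichloroborane 3 (not isolated), via ketimine 4 (not isolated)
Conditions: BCl3 (1.1 equiv, 1 M in toluene), 0 °C; then 2 (1.2 equiv), AlCl3 (1.1 equiv), toluene, reflux, 8 h; then 2 M aq HCl, 80 °C, 0.5 h
Reagents that add atoms: water, SMILES O (supplies the ketone oxygen)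
Why: Sugasawa ortho-acylation, in which the N–BCl2 group of 3 delivers the AlCl3-activated nitrile to the ortho position only, through a six-membered transition state, and acid hydrolysis of ketimine 4 gives the ketone; secondary N-alkylanilines are good substrates and no stereocentre is formed.

**Step 2**
Reactants: 5 1-[2-(methylamino)phenyl]octadecan-1-one
Product: 8 1-methyl-2-pentadecylquinolin-4(1H)-one, via enone 6 (not isolated), via dihydroquinolone 7 (not isolated)
Conditions: Cu(OAc)2 (10 mol %), 2,2′-bipyridine (10 mol %), TEMPO (4.4 equiv), 1,2-dichlorobenzene, 120 °C, N2, 24 h
Reagents that add atoms: none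
Why: Proposed new method: a double dehydrogenative 6-endo aza-Michael annulation of a saturated ortho-(alkylamino)aryl alkyl ketone, in which Cu(II)/bpy binds the N,O-chelating amino ketone as its enolate and TEMPO removes the α- and β-hydrogens (2 TEMPO → 2 TEMPO-H) to give (E)-enone 6, the ortho N–H then adds 6-endo-trig to the Cu-activated enone and forms the N1–C2 bond (dihydroquinolone 7, racemic at C2), and a second Cu/TEMPO desaturation of 7 (α,β-desaturation or C2–H oxidation to the iminium and tautomerisation, both converging) gives the vinylogous amide 8 as the thermodynamic sink; the closest known reaction types are the Cu/TEMPO dehydrogenation–conjugate addition (intermolecular β-functionalisation) of aryl alkyl ketones and the Pd/O2 dehydrogenative cyclisation of 2′-hydroxy- or 2′-amino-dihydrochalcones, and to my knowledge neither has been shown for an unactivated long-chain alkyl ketone closed by an N-alkylamine with a second desaturation in the same pot.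

**Compound list**
1 | N-methylaniline | CNc1ccccc1 | starting material
2 | octadecanenitrile (stearonitrile) | CCCCCCCCCCCCCCCCCC#N | starting material
3 | dichloro(N-methylanilino)borane | CN(B(Cl)Cl)c1ccccc1 | intermediate
4 | 1-[2-(methylamino)phenyl]octadecan-1-imine (present in the flask as its boron/aluminium complex, drawn as the free ketimine) | CCCCCCCCCCCCCCCCCC(=N)c1ccccc1NC | intermediate
5 | 1-[2-(methylamino)phenyl]octadecan-1-one | CCCCCCCCCCCCCCCCCC(=O)c1ccccc1NC | intermediate
6 | (E)-1-[2-(methylamino)phenyl]octadec-2-en-1-one | CCCCCCCCCCCCCCC/C=C/C(=O)c1ccccc1NC | intermediate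
7 | rac-1-methyl-2-pentadecyl-2,3-dihydroquinolin-4(1H)-one | CCCCCCCCCCCCCCCC1CC(=O)c2ccccc2N1C | intermediate
8 | 1-methyl-2-pentadecylquinolin-4(1H)-one (achiral) | CCCCCCCCCCCCCCCc1cc(=O)c2ccccc2n1C | target

**Total step count:** 2
**Longest linear sequence:** 2

**Steps most likely to fail** (the route has only two steps, so both are ranked and there is no third):

1. Step 2 (the proposed new method). Main risks:
   - 5-exo α-amination of the Cu enolate to an indoxyl instead of desaturation;
   - oxidation of the N-methyl group;
   - catalyst sequestration by the N,O-chelating substrate;
   - further desaturation into the chain.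

   Fallback, known chemistry throughout, setting out from 5 and coming back at 8: 5 is treated with LiHMDS (2.2 equiv) and TMSCl (THF, −78 °C; NaHCO3 work-up cleaves the N–Si bond) to give the silyl enol ether (Z)-N-methyl-2-[1-(trimethylsilyloxy)octadec-1-en-1-yl]aniline F2. Saegusa–Ito oxidation (Pd(OAc)2, MeCN, rt) gives enone 6, which closes with catalytic TsOH to dihydroquinolone 7, isolated in this variant. DDQ (dioxane, 80 °C) then dehydrogenates 7 to 8. This replaces the one-pot cascade with three stepwise operations.

2. Step 1. Main risks:
   - N-attack on the nitrile (amidine formation) in place of ortho C-acylation;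
   - incomplete conversion with the waxy long-chain nitrile.

   Fallback, setting out from 2 and coming back at ketimine 4 (and so 5): commercial 2-bromo-N-methylaniline is treated with n-BuLi (2.1 equiv, Et2O, −78 → 0 °C; N–H deprotonation, then Br/Li exchange) to give N,2-dilithio-N-methylaniline F1. F1 adds to nitrile 2 (−78 °C → rt) to give, after aqueous HCl, ketimine 4, which hydrolyses to 5 as in step 1. This swaps the Lewis-acid electrophilic substitution for an aryl-carbanion addition, so ortho selectivity is fixed by the bromine.

**Further compounds**
F1 | step 1 | N,2-dilithio-N-methylaniline | [Li]c1ccccc1N([Li])C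
F2 | step 2 | (Z)-N-methyl-2-[1-(trimethylsilyloxy)octadec-1-en-1-yl]aniline | CCCCCCCCCCCCCCCC/C=C(\O[Si](C)(C)C)c1ccccc1NC
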